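A direct plan would assemble the whole furanoterpenoid chain first, convert its C20 terminus into the bromide A1, and acylate the Grignard reagent of A1 with the enolate of diethyl oxalpropionate A2 to give the diketo ester A3. It would then close the lactone by base-promoted enol-lactonisation to the 20Z tetronic acid A4, acylate this to the 20Z stearate A5, and invert the ylidene alkene by triplet sensitisation. Its weakest steps would be three. The single acylation of an oxalyl ester by a Grignard reagent next to an enolate would have no close precedent and would compete with proton transfer and double addition. The enol-lactonisation would be equally unprecedented and could deliver only the more stable Z alkene. The last-step Z-to-E photoisomerisation would end in a photostationary mixture of unknown composition that must be separated and recycled.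

The new route disconnects the butenolide at the bond between the ring oxygen and C21, an sp2 carbon of the furan-2(5H)-one ring, and not at the acyl carbon. Because C21 is vinylic, the 20E geometry can be stored in an (E)-vinyl bromide (Br trans to C18) made by kinetic olefination of the C20 aldehyde. The key step, a copper-catalysed intramolecular O-vinylation of a β-keto acid, closes the ring and installs the exocyclic alkene with retention in one operation. It removes the oxalate acylation by a Grignard reagent, the thermodynamically controlled enol-lactonisation and the final photoisomerisation; C18 is set by an enzymatic alkene reduction.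

Key step: step 7

Remark: atoms are numbered as in variabilin (furan C1–C4, chain C5–C20 with the stereocentre C18, lactone carbons C21–C24, ring oxygen between C21 and C24). C18 is S in the target and in every intermediate from 7 on, because the ranking of its substituents does not change.

Step 1
Reactants: 1 3-(chloromethyl)furan; 2 (2E,6E)-farnesyl bromide
Product: 4 ambliofuran [3-[(3E,7E)-4,8,12-trimethyltrideca-3,7,11-trien-1-yl]furan], via (furan-3-ylmethyl)magnesium chloride 3 (not isolated)
Conditions: 1, Mg, THF, 0 °C → rt; then 2, Li2CuCl4 (3 mol %), THF, −10 → 0 °C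
Reagents that add atoms: none
Why: Copper-catalysed coupling of a Grignard reagent with a primary allylic bromide (Kochi coupling) substitutes bromide directly at C6 without allylic transposition, so both E alkenes of 2 are kept and no stereocentre is formed.

Step 2
Reactants: 4 ambliofuran; 5 methacrolein (2-methylprop-2-enal)
Product: 6 (2E,6E,10E)-13-(furan-3-yl)-2,6,10-trimethyltrideca-2,6,10-trienal
Conditions: 5 (10 equiv), second-generation Hoveyda–Grubbs catalyst RuCl2(H2IMes)(=CH-C6H4-2-OiPr) (5 mol % in two portions), CH2Cl2, 40 °C, argon sweep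
Reagents that add atoms: none
Why: Olefin cross-metathesis: of the three trisubstituted alkenes only the isopropylidene terminus is open enough to enter the ruthenium alkylidene cycle (each inner alkene carries a chain on both carbons), it exchanges its =CMe2 end for =C(Me)CHO with loss of isobutene, and the conjugated enal should form as the E isomer; no stereocentre is formed.

Step 3
Reactants: 6 (2E,6E,10E)-13-(furan-3-yl)-2,6,10-trimethyltrideca-2,6,10-trienal
Product: 7 (2S,6E,10E)-13-(furan-3-yl)-2,6,10-trimethyltrideca-6,10-dienal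
Conditions: ene-reductase of the Old Yellow Enzyme family (variant chosen by screening for the 2S aldehyde), NAD+ (2 mol %), HCO2Na (3 equiv), formate dehydrogenase, phosphate buffer pH 7.0/t-BuOMe (two phases), 25 °C; organic phase dried and used at once
Reagents that add atoms: none
Why: Ene-reductase (flavin-dependent alkene reductase) bioreduction of an α-methyl enal: hydride passes from the reduced flavin to C17 and a tyrosine proton to C18 on the opposite face, so the active site sets C18 (S for the enzyme chosen), and the two unactivated trisubstituted alkenes and the furan are not substrates.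

Step 4
Reactants: 7 (2S,6E,10E)-13-(furan-3-yl)-2,6,10-trimethyltrideca-6,10-dienal; 8 methyl bis(2,2,2-trifluoroethyl)phosphonoacetate
Product: 10 methyl (2E,4S,8E,12E)-2-bromo-15-(furan-3-yl)-4,8,12-trimethylpentadeca-2,8,12-trienoate, via methyl bromo[bis(2,2,2-trifluoroethoxy)phosphoryl]acetate 9 (not isolated)
Conditions: 8 (1.6 equiv), NaH, THF, 0 °C, then Br2 (1.0 equiv to 8), −10 °C; KN(SiMe3)2 (1.3 equiv), 18-crown-6, THF, −78 °C; then 7, −78 °C, 2 h; aq. NH4Cl; minor Z isomer removed by chromatography
Reagents that add atoms: bromine, BrBr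
Why: Horner–Wadsworth–Emmons olefination in its Still–Gennari form with an α-bromo phosphonate: the trifluoroethyl esters make elimination from the kinetically formed adduct faster than its reversal, so the chain should end cis to the ester and trans to bromine ((E)-α-bromoacrylate), the geometry that later becomes 20E; 9 is the strongest C–H acid in the bromination mixture and is the species deprotonated, and at −78 °C the α-stereocentre of 7 (C18) is not enolised.

Step 5
Reactants: 10 methyl (2E,4S,8E,12E)-2-bromo-15-(furan-3-yl)-4,8,12-trimethylpentadeca-2,8,12-trienoate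
Product: 11 (2E,4S,8E,12E)-2-bromo-15-(furan-3-yl)-4,8,12-trimethylpentadeca-2,8,12-trienoic acid
Conditions: LiOH·H2O (3 equiv), THF/H2O (3:1), 0 °C → rt; cold 0.5 M HCl to pH 3
Reagents that add atoms: lithium hydroxide, [Li+].[OH-]
Why: Saponification of the methyl ester (acyl substitution by hydroxide) leaves the vinylic bromide, the alkene geometry and C18 unchanged and frees the acid for activation.

Step 6
Reactants: 11 (2E,4S,8E,12E)-2-bromo-15-(furan-3-yl)-4,8,12-trimethylpentadeca-2,8,12-trienoic acid; 12 propanoic acid
Product: 15 (4E,6S,10E,14E)-4-bromo-17-(furan-3-yl)-2,6,10,14-tetramethyl-3-oxoheptadeca-4,10,14-trienoic acid (C2 epimers), via acyl imidazolide 13 (not isolated), via dilithium propanoate enediolate 14 (not isolated)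
Conditions: 11, CDI (1.1 equiv), THF, rt, 1 h, then argon purge; separately 12 (3.3 equiv), LiN(iPr)2 (6.6 equiv), THF, −78 → 0 °C; imidazolide solution added at −78 °C, 1 h; cold 0.5 M HCl to pH 3; extracted at 0 °C and used crude
Reagents that add atoms: none
Why: Acylation of a carboxylic acid dianion (enediolate) by an N-acylimidazole is a Claisen-type C-acylation that gives the β-keto acid directly, the product being held in the flask as its enolate–carboxylate and so shielded from a second acylation and from decarboxylation; the hard enediolate should attack the activated carbonyl and not C20, the vinylic bromide, its geometry and C18 are untouched, and the new centre C23 is unselective and later becomes sp2.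

Step 7
Reactants: 15 (4E,6S,10E,14E)-4-bromo-17-(furan-3-yl)-2,6,10,14-tetramethyl-3-oxoheptadeca-4,10,14-trienoic acid
Product: 16 (5E)-5-[(2S,6E,10E)-13-(furan-3-yl)-2,6,10-trimethyltrideca-6,10-dien-1-ylidene]-4-hydroxy-3-methylfuran-2(5H)-one [(18S,20E)-variabilin]
Conditions: crude 15, CuI (10 mol %), 1,10-phenanthroline (20 mol %), Cs2CO3 (2.5 equiv), degassed THF (0.02 M), 45 °C; cold 0.5 M HCl to pH 3
Reagents that add atoms: none
Why: The caesium carboxylate of 15 binds the monovalent copper–phenanthroline complex, the neighbouring vinylic C21–Br bond adds oxidatively to give a six-membered alkenyl(carboxylato) trivalent-copper metallacycle, and C–O reductive elimination closes the lactone; the closest known reaction type is the copper-catalysed intramolecular O-vinylation of 4-bromoalk-4-enoic acids to γ-ylidene butyrolactones (Ullmann-type vinylation). The furan-2(5H)-one ring closes in the 5-exo mode by ipso substitution at the sp2 carbon C21, and the product leaves the cycle as the stabilised tetronate anion. No stereocentre is formed: C18 is a spectator, and the alkene geometry is copied because both the formation of the copper–carbon bond and the reductive elimination go with retention at C21, so bromine trans to C18 in 15 becomes the ring oxygen trans to C18, which is 20E. The step needs oxygen attack at C21 in preference to conjugate (6-endo) attack at C20, to decarboxylation and to E/Z scrambling; the first is secured because copper can insert only into the C–Br bond, the others because under Cs2CO3 the substrate is held as its enolate–carboxylate, which is no Michael acceptor and cannot lose CO2, and because the temperature stays at 45 °C.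

Step 8
Reactants: 16 (5E)-5-[(2S,6E,10E)-13-(furan-3-yl)-2,6,10-trimethyltrideca-6,10-dien-1-ylidene]-4-hydroxy-3-methylfuran-2(5H)-one; 17 stearoyl chloride
Product: 18 (2E)-2-[(2S,6E,10E)-13-(furan-3-yl)-2,6,10-trimethyltrideca-6,10-dien-1-ylidene]-4-methyl-5-oxo-2,5-dihydrofuran-3-yl octadecanoate (CNP0018186.1)
Conditions: 17 (1.2 equiv), Et3N (1.5 equiv), CH2Cl2, −20 → 0 °C
Reagents that add atoms: none
Why: O-Acylation of a tetronic acid (a vinylogous carboxylic acid) by an acid chloride: C23 carries the methyl group, so only the oxygen on C22 is acylated, and neither C18 nor the 20E alkene takes part.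

**Compound list**
1 | 3-(chloromethyl)furan | ClCc1ccoc1 | starting material
2 | (2E,6E)-farnesyl bromide, (2E,6E)-1-bromo-3,7,11-trimethyldodeca-2,6,10-triene | CC(C)=CCC/C(C)=C/CC/C(C)=C/CBr | starting material
3 | (furan-3-ylmethyl)magnesium chloride (not isolated) | Cl[Mg]Cc1ccoc1 | intermediate
4 | ambliofuran, 3-[(3E,7E)-4,8,12-trimethyltrideca-3,7,11-trien-1-yl]furan | CC(C)=CCC/C(C)=C/CC/C(C)=C/CCc1ccoc1 | intermediate
5 | methacrolein, 2-methylprop-2-enal | CC(=C)C=O | starting material
6 | (2E,6E,10E)-13-(furan-3-yl)-2,6,10-trimethyltrideca-2,6,10-trienal | O=C/C(C)=C/CC/C(C)=C/CC/C(C)=C/CCc1ccoc1 | intermediate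
7 | (2S,6E,10E)-13-(furan-3-yl)-2,6,10-trimethyltrideca-6,10-dienal | O=C[C@@H](C)CCC/C(C)=C/CC/C(C)=C/CCc1ccoc1 | intermediate
8 | methyl bis(2,2,2-trifluoroethyl)phosphonoacetate, methyl 2-[bis(2,2,2-trifluoroethoxy)phosphoryl]acetate | COC(=O)CP(=O)(OCC(F)(F)F)OCC(F)(F)F | starting material
9 | methyl bromo[bis(2,2,2-trifluoroethoxy)phosphoryl]acetate (racemic, not isolated) | COC(=O)C(Br)P(=O)(OCC(F)(F)F)OCC(F)(F)F | intermediate
10 | methyl (2E,4S,8E,12E)-2-bromo-15-(furan-3-yl)-4,8,12-trimethylpentadeca-2,8,12-trienoate | COC(=O)/C(Br)=C\[C@@H](C)CCC/C(C)=C/CC/C(C)=C/CCc1ccoc1 | intermediate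
11 | (2E,4S,8E,12E)-2-bromo-15-(furan-3-yl)-4,8,12-trimethylpentadeca-2,8,12-trienoic acid | OC(=O)/C(Br)=C\[C@@H](C)CCC/C(C)=C/CC/C(C)=C/CCc1ccoc1 | intermediate
12 | propanoic acid | CCC(=O)O | starting material
13 | 1-[(2E,4S,8E,12E)-2-bromo-15-(furan-3-yl)-4,8,12-trimethylpentadeca-2,8,12-trienoyl]-1H-imidazole (not isolated) | O=C(/C(Br)=C\[C@@H](C)CCC/C(C)=C/CC/C(C)=C/CCc1ccoc1)n1ccnc1 | intermediate
14 | dilithium enediolate of propanoic acid, dilithium prop-1-ene-1,1-diolate (not isolated) | CC=C([O-])[O-].[Li+].[Li+] | intermediate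
15 | (4E,6S,10E,14E)-4-bromo-17-(furan-3-yl)-2,6,10,14-tetramethyl-3-oxoheptadeca-4,10,14-trienoic acid (C2 epimers) | OC(=O)C(C)C(=O)/C(Br)=C\[C@@H](C)CCC/C(C)=C/CC/C(C)=C/CCc1ccoc1 | intermediate
16 | (5E)-5-[(2S,6E,10E)-13-(furan-3-yl)-2,6,10-trimethyltrideca-6,10-dien-1-ylidene]-4-hydroxy-3-methylfuran-2(5H)-one, (18S,20E)-variabilin | OC1=C(C)C(=O)O/C1=C/[C@@H](C)CCC/C(C)=C/CC/C(C)=C/CCc1ccoc1 | intermediate
17 | stearoyl chloride, octadecanoyl chloride | CCCCCCCCCCCCCCCCCC(=O)Cl | starting material
18 | (2E)-2-[(2S,6E,10E)-13-(furan-3-yl)-2,6,10-trimethyltrideca-6,10-dien-1-ylidene]-4-methyl-5-oxo-2,5-dihydrofuran-3-yl octadecanoate | CCCCCCCCCCCCCCCCCC(=O)OC1=C(C)C(=O)O/C1=C/[C@@H](C)CCC/C(C)=C/CC/C(C)=C/CCc1ccoc1 | target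

Total step count: 8. Longest linear sequence: 8 steps (1 or 2 to 18).

Steps most likely to fail:

Step 7. The β-keto carboxylate could lose carbon dioxide before ring closure, the carboxylate could add in the conjugate 6-endo sense, or the vinyl bromide geometry could erode by reversible conjugate addition. The fallback sets out from 15. The ketone would be reduced (NaBH4, CeCl3·7H2O, MeOH, −40 °C) to (4E,6S,10E,14E)-4-bromo-17-(furan-3-yl)-3-hydroxy-2,6,10,14-tetramethylheptadeca-4,10,14-trienoic acid F1, which can neither decarboxylate nor act as a Michael acceptor. The same copper-catalysed O-vinylation (CuI, 1,10-phenanthroline, Cs2CO3, THF, 65 °C), now on the unactivated substrate type for which it is established, should give (5E)-5-[(2S,6E,10E)-13-(furan-3-yl)-2,6,10-trimethyltrideca-6,10-dien-1-ylidene]-4-hydroxy-3-methyloxolan-2-one F2. Oxidation of its secondary alcohol with Dess–Martin periodinane (NaHCO3, CH2Cl2) and enolisation would return the route at 16.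

Step 6. The strongly basic dianion could deprotonate C18 or add in the conjugate sense, and the β-keto acid could decarboxylate during the acidic work-up. The fallback sets out from 11 and replaces the acylation by an aldol addition. Amide formation (MeNHOMe·HCl, EDC·HCl, iPr2NEt) would give (2E,4S,8E,12E)-2-bromo-15-(furan-3-yl)-N-methoxy-N,4,8,12-tetramethylpentadeca-2,8,12-trienamide F3. Reduction with iBu2AlH at −78 °C would give (2E,4S,8E,12E)-2-bromo-15-(furan-3-yl)-4,8,12-trimethylpentadeca-2,8,12-trienal F4. 1,2-Addition of the enediolate 14 at −78 °C would give the hydroxy acid F1, from which the route would continue as in the fallback to step 7 through the hydroxy lactone F2 and come back at 16.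

Step 3. The very lipophilic enal could be converted poorly in the aqueous medium, or the α-methyl aldehyde could racemise at C18 during a slow reaction. The fallback sets out from 6. Luche reduction (NaBH4, CeCl3·7H2O, MeOH) would give (2E,6E,10E)-13-(furan-3-yl)-2,6,10-trimethyltrideca-2,6,10-trien-1-ol F5. Hydroxyl-directed asymmetric hydrogenation (H2, Ru(OAc)2[(S)-BINAP] or its antipode, whichever gives the 2S product by Mosher analysis, MeOH) would give (2S,6E,10E)-13-(furan-3-yl)-2,6,10-trimethyltrideca-6,10-dien-1-ol F6. Dess–Martin oxidation would return the route at 7.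

Further compounds
F1 | step 7 | (4E,6S,10E,14E)-4-bromo-17-(furan-3-yl)-3-hydroxy-2,6,10,14-tetramethylheptadeca-4,10,14-trienoic acid (C2/C3 diastereomers) | OC(=O)C(C)C(O)/C(Br)=C\[C@@H](C)CCC/C(C)=C/CC/C(C)=C/CCc1ccoc1
F2 | step 7 | (5E)-5-[(2S,6E,10E)-13-(furan-3-yl)-2,6,10-trimethyltrideca-6,10-dien-1-ylidene]-4-hydroxy-3-methyloxolan-2-one (C3/C4 diastereomers) | CC1C(O)/C(=C\[C@@H](C)CCC/C(C)=C/CC/C(C)=C/CCc2ccoc2)OC1=O
F3 | step 6 | (2E,4S,8E,12E)-2-bromo-15-(furan-3-yl)-N-methoxy-N,4,8,12-tetramethylpentadeca-2,8,12-trienamide | CON(C)C(=O)/C(Br)=C\[C@@H](C)CCC/C(C)=C/CC/C(C)=C/CCc1ccoc1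
F4 | step 6 | (2E,4S,8E,12E)-2-bromo-15-(furan-3-yl)-4,8,12-trimethylpentadeca-2,8,12-trienal | O=C/C(Br)=C\[C@@H](C)CCC/C(C)=C/CC/C(C)=C/CCc1ccoc1
F5 | step 3 | (2E,6E,10E)-13-(furan-3-yl)-2,6,10-trimethyltrideca-2,6,10-trien-1-ol | OC/C(C)=C/CC/C(C)=C/CC/C(C)=C/CCc1ccoc1
F6 | step 3 | (2S,6E,10E)-13-(furan-3-yl)-2,6,10-trimethyltrideca-6,10-dien-1-ol | OC[C@@H](C)CCC/C(C)=C/CC/C(C)=C/CCc1ccoc1
A1 | direct plan | 3-[(3E,7E,12S)-13-bromo-4,8,12-trimethyltrideca-3,7-dien-1-yl]furan | BrC[C@@H](C)CCC/C(C)=C/CC/C(C)=C/CCc1ccoc1
A2 | direct plan | diethyl oxalpropionate, diethyl 2-methyl-3-oxobutanedioate | CCOC(=O)C(C)C(=O)C(=O)OCC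
A3 | direct plan | ethyl (6S,10E,14E)-17-(furan-3-yl)-2,6,10,14-tetramethyl-3,4-dioxoheptadeca-10,14-dienoate | CCOC(=O)C(C)C(=O)C(=O)C[C@@H](C)CCC/C(C)=C/CC/C(C)=C/CCc1ccoc1
A4 | direct plan | (5Z)-5-[(2S,6E,10E)-13-(furan-3-yl)-2,6,10-trimethyltrideca-6,10-dien-1-ylidene]-4-hydroxy-3-methylfuran-2(5H)-one | OC1=C(C)C(=O)O/C1=C\[C@@H](C)CCC/C(C)=C/CC/C(C)=C/CCc1ccoc1
A5 | direct plan | (2Z)-2-[(2S,6E,10E)-13-(furan-3-yl)-2,6,10-trimethyltrideca-6,10-dien-1-ylidene]-4-methyl-5-oxo-2,5-dihydrofuran-3-yl octadecanoate | CCCCCCCCCCCCCCCCCC(=O)OC1=C(C)C(=O)O/C1=C\[C@@H](C)CCC/C(C)=C/CC/C(C)=C/CCc1ccoc1
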